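The route rests on opening the lactone ring of the 5-methylcoumarin (O1, C2, C3, C4, C4a, C8a) at O1–C2 and C3=C4. This reveals an allylic ester of 6-methylsalicylic acid in which the ester oxygen already sits on the future C4, so the ether link never has to be made by alkylating an ambident 4-hydroxycoumarin. In a single operation ketenylidenetriphenylphosphorane supplies C2 and C3: the phenol is acylated, and the ylide so formed olefinates the adjacent ester carbonyl, fusing the pyranone ring to the methyl-bearing benzene ring. The precursor is the complete (2'Z)-configured C1'–C8' side chain as that ester, with the hydroxymethyl group as tert-butyldiphenylsilyl ether and C6' as (R)-triethylsilyl ether.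

Key step: step 10

Remark: C1'–C8' number the octadienyl chain from the ether CH2, and C10' is the hydroxymethyl carbon on C3'; the target is (2'Z,6'S). Ketenylidenetriphenylphosphorane, the (S)-oxazaborolidine catalyst, catecholborane and methoxytrimethylsilane are taken as purchased reagents. Abbreviations: PMB = 4-methoxybenzyl, TBDPS = tert-butyldiphenylsilyl.

Step 1
Reactants: 1 methyl acrylate; 2 (4-methoxybenzyloxy)acetaldehyde
Product: 3 methyl 3-hydroxy-4-[(4-methoxybenzyl)oxy]-2-methylidenebutanoate (racemic)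
Conditions: 1 (3 equiv), 1,4-diazabicyclo[2.2.2]octane (0.5 equiv), MeOH, rt, 3 d
Reagents that add atoms: none
Why: Morita–Baylis–Hillman reaction, in which the amine adds to the acrylate, the resulting enolate attacks the reactive α-alkoxy aldehyde and elimination regenerates the amine; the carbinol centre is formed racemic, which does not matter because it is erased in step 5.

Step 2
Reactants: 3 methyl 3-hydroxy-4-[(4-methoxybenzyl)oxy]-2-methylidenebutanoate
Product: 4 4-[(4-methoxybenzyl)oxy]-2-methylidenebutane-1,3-diol (racemic)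
Conditions: i-Bu2AlH (3.5 equiv), CH2Cl2, −78 → 0 °C; aq. KNaC4H4O6
Reagents that add atoms: none
Why: Hydride 1,2-reduction of the acrylate ester by i-Bu2AlH, the usual conversion of Baylis–Hillman adducts into 2-methylidene-1,3-diols, leaves the PMB ether and the 1,1-disubstituted olefin untouched.

Step 3
Reactants: 4 4-[(4-methoxybenzyl)oxy]-2-methylidenebutane-1,3-diol
Product: 5 3-{[(tert-butyldiphenylsilyl)oxy]methyl}-1-[(4-methoxybenzyl)oxy]but-3-en-2-ol (racemic)
Conditions: TBDPSCl (1.05 equiv), imidazole, CH2Cl2, −20 → 0 °C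
Reagents that add atoms: tert-butyl(chloro)diphenylsilane, CC(C)(C)[Si](Cl)(c1ccccc1)c1ccccc1
Why: Silylation with the bulky chlorosilane is selective for the primary over the secondary allylic hydroxyl, so the robust C10' protecting group is installed while the carbinol needed for the Claisen step stays free.

Step 4
Reactants: 6 3-methylbut-3-en-2-one
Product: 7 3,3-dimethoxy-2-methylbut-1-ene
Conditions: MeOSiMe3 (2.5 equiv), Me3SiOTf (2 mol %), CH2Cl2, −78 → −20 °C; pyridine quench, distillation
Reagents that add atoms: methoxytrimethylsilane, CO[Si](C)(C)C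
Why: Noyori acetalization, in which Me3SiOTf-catalysed exchange with the silyl methyl ether converts the ketone into its dimethyl ketal at low temperature without free methanol, so neither conjugate addition to the enone nor double-bond migration competes.

Step 5
Reactants: 5 3-{[(tert-butyldiphenylsilyl)oxy]methyl}-1-[(4-methoxybenzyl)oxy]but-3-en-2-ol; 7 3,3-dimethoxy-2-methylbut-1-ene
Product: 10 (6Z)-6-{[(tert-butyldiphenylsilyl)oxy]methyl}-8-[(4-methoxybenzyl)oxy]-2-methylocta-1,6-dien-3-one, via mixed ketal 8 (not isolated), via allyl dienyl ether 9 (not isolated)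
Conditions: 7 (4 equiv), 2,4-dinitrophenol (10 mol %), BHT (1 mol %), toluene, 110 °C, MeOH distilled off
Reagents that add atoms: none
Why: Ketal Claisen rearrangement (Saucy–Marbet/Johnson type), in which acid-catalysed exchange and loss of methanol give allyl dienyl ether 9, whose [3,3] shift through a chair with CH2OPMB equatorial (an axial position would clash with the isopropenyl group on the former ketal carbon) forms the C4'–C5' bond, the isopropenyl ketone and the trisubstituted olefin with CH2OPMB trans to the new chain, that is (2'Z).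

Step 6
Reactants: 10 (6Z)-6-{[(tert-butyldiphenylsilyl)oxy]methyl}-8-[(4-methoxybenzyl)oxy]-2-methylocta-1,6-dien-3-one
Product: 11 (3R,6Z)-6-{[(tert-butyldiphenylsilyl)oxy]methyl}-8-[(4-methoxybenzyl)oxy]-2-methylocta-1,6-dien-3-ol
Conditions: (S)-1-methyl-3,3-diphenyltetrahydro-1H,3H-pyrrolo[1,2-c][1,3,2]oxazaborole (20 mol %), catecholborane (1.5 equiv), toluene, −78 °C; aq. NaOH wash
Reagents that add atoms: none
Why: Corey–Bakshi–Shibata reduction, in which the (S)-oxazaborolidine binds the ketone with the isopropenyl group as the large substituent and directs hydride to the face that gives the (R)-allylic alcohol at C6', while catecholborane at −78 °C does not hydroborate the olefins.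

Step 7
Reactants: 11 (3R,6Z)-6-{[(tert-butyldiphenylsilyl)oxy]methyl}-8-[(4-methoxybenzyl)oxy]-2-methylocta-1,6-dien-3-ol
Product: 12 (3R,6Z)-6-{[(tert-butyldiphenylsilyl)oxy]methyl}-8-[(4-methoxybenzyl)oxy]-2-methyl-3-[(triethylsilyl)oxy]octa-1,6-diene
Conditions: Et3SiCl (1.3 equiv), imidazole, CH2Cl2, 0 °C
Reagents that add atoms: chlorotriethylsilane, CC[Si](Cl)(CC)CC
Why: Standard silylation masks the secondary allylic alcohol as a triethylsilyl ether that is stable to the oxidative debenzylation, the Mitsunobu reaction and the ylide step yet far more acid-labile than the TBDPS ether.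

Step 8
Reactants: 12 (3R,6Z)-6-{[(tert-butyldiphenylsilyl)oxy]methyl}-8-[(4-methoxybenzyl)oxy]-2-methyl-3-[(triethylsilyl)oxy]octa-1,6-diene
Product: 13 (2Z,6R)-3-{[(tert-butyldiphenylsilyl)oxy]methyl}-7-methyl-6-[(triethylsilyl)oxy]octa-2,7-dien-1-ol
Conditions: 2,3-dichloro-5,6-dicyano-1,4-benzoquinone (DDQ, 1.3 equiv), CH2Cl2/pH 7 phosphate buffer (10:1), 0 °C
Reagents that add atoms: none
Why: Oxidative PMB cleavage, in which DDQ abstracts hydride from the electron-rich benzylic position and water hydrolyses the oxocarbenium ion to the C1' allylic alcohol, the buffer protecting the triethylsilyl ether from the acidic hydroquinone.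

Step 9
Reactants: 13 (2Z,6R)-3-{[(tert-butyldiphenylsilyl)oxy]methyl}-7-methyl-6-[(triethylsilyl)oxy]octa-2,7-dien-1-ol; 14 6-methylsalicylic acid
Product: 15 (2Z,6R)-3-{[(tert-butyldiphenylsilyl)oxy]methyl}-7-methyl-6-[(triethylsilyl)oxy]octa-2,7-dien-1-yl 2-hydroxy-6-methylbenzoate
Conditions: PPh3 (1.3 equiv), diisopropyl azodicarboxylate (1.3 equiv), THF, 0 °C → rt
Reagents that add atoms: none
Why: Mitsunobu esterification, in which the carboxylate (far more acidic than the hydrogen-bonded phenol) displaces the primary allylic oxyphosphonium group by SN2 at carbon, so the steric shielding of the 2,6-disubstituted carboxyl group is irrelevant.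

Step 10
Reactants: 15 (2Z,6R)-3-{[(tert-butyldiphenylsilyl)oxy]methyl}-7-methyl-6-[(triethylsilyl)oxy]octa-2,7-dien-1-yl 2-hydroxy-6-methylbenzoate; 16 ketenylidenetriphenylphosphorane
Product: 18 4-{[(2Z,6R)-3-{[(tert-butyldiphenylsilyl)oxy]methyl}-7-methyl-6-[(triethylsilyl)oxy]octa-2,7-dien-1-yl]oxy}-5-methyl-2H-chromen-2-one, via ester ylide 17 (not isolated)
Conditions: 16 (1.3 equiv), toluene, 80 °C, argon
Reagents that add atoms: none
Why: The phenol O–H adds across the ylide C=C of 16 (O1–C2 bond) to give the aryloxycarbonyl-stabilised phosphorane 17, whose ylide carbon attacks the neighbouring ester carbonyl; the oxaphosphetane collapses with loss of Ph3PO and leaves the C3=C4 double bond. This is the known addition–intramolecular Wittig olefination of hydroxy esters with ketenylidenetriphenylphosphorane (tetronates from α-hydroxy esters, 4-alkoxycoumarins from salicylates). The pyranone ring (O1, C2, C3, C4, C4a, C8a) closes in a 6-exo-trig mode at the ester carbonyl, whose C=O bond lies outside the new ring. No stereocentre is formed, and C6' and the (2'Z) olefin are not touched. The step needs capture of the ylide by the phenol alone and olefination of an ester twisted by the peri methyl group: the first is secured by silylation of both other hydroxyls, the second by the intramolecular six-membered closure, and a bath temperature of at most 80 °C should keep the 4-allyloxycoumarin from a Claisen shift to C3. Because the ester alkoxy oxygen becomes the C4 ether oxygen, the choice between O- and C3-alkylation of a 4-hydroxycoumarin anion never arises.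

Step 11
Reactants: 18 4-{[(2Z,6R)-3-{[(tert-butyldiphenylsilyl)oxy]methyl}-7-methyl-6-[(triethylsilyl)oxy]octa-2,7-dien-1-yl]oxy}-5-methyl-2H-chromen-2-one
Product: 19 4-{[(2Z,6R)-3-{[(tert-butyldiphenylsilyl)oxy]methyl}-6-hydroxy-7-methylocta-2,7-dien-1-yl]oxy}-5-methyl-2H-chromen-2-one
Conditions: pyridinium p-toluenesulfonate (0.2 equiv), MeOH/CH2Cl2 (1:1), 0 °C
Reagents that add atoms: none
Why: Acid-catalysed methanolysis cleaves the secondary triethylsilyl ether far faster than the bulky primary TBDPS ether and does not affect the vinylogous carbonate of the coumarin.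

Step 12
Reactants: 19 4-{[(2Z,6R)-3-{[(tert-butyldiphenylsilyl)oxy]methyl}-6-hydroxy-7-methylocta-2,7-dien-1-yl]oxy}-5-methyl-2H-chromen-2-one
Product: 20 (3R,6Z)-6-{[(tert-butyldiphenylsilyl)oxy]methyl}-2-methyl-8-[(5-methyl-2-oxo-2H-chromen-4-yl)oxy]octa-1,6-dien-3-yl methanesulfonate
Conditions: Ms2O (1.5 equiv), Et3N (2.5 equiv), CH2Cl2, −20 °C; used crude
Reagents that add atoms: methanesulfonic anhydride, CS(=O)(=O)OS(C)(=O)=O
Why: O-Sulfonylation with the anhydride proceeds with retention at C6' and, unlike MsCl, introduces no chloride that could displace the labile secondary allylic mesylate, which is used at once without chromatography.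

Step 13
Reactants: 21 2,3-dimethylbut-2-ene
Product: 23 2-methoxyprop-2-yl hydroperoxide, via acetone O-oxide 22 (not isolated)
Conditions: O3, CH2Cl2/MeOH (4:1), −78 °C; N2 purge, careful concentration behind a shield
Reagents that add atoms: ozone, [O-][O+]=O; methanol, CO
Why: Ozonolysis in methanol (Criegee mechanism), in which cycloreversion of the primary ozonide gives acetone and acetone O-oxide, the latter being trapped by methanol as the α-methoxy hydroperoxide.

Step 14
Reactants: 20 (3R,6Z)-6-{[(tert-butyldiphenylsilyl)oxy]methyl}-2-methyl-8-[(5-methyl-2-oxo-2H-chromen-4-yl)oxy]octa-1,6-dien-3-yl methanesulfonate; 23 2-methoxyprop-2-yl hydroperoxide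
Product: 24 4-{[(2Z,6S)-3-{[(tert-butyldiphenylsilyl)oxy]methyl}-6-[(2-methoxypropan-2-yl)peroxy]-7-methylocta-2,7-dien-1-yl]oxy}-5-methyl-2H-chromen-2-one
Conditions: 23 (2 equiv), CsOH·H2O (1.3 equiv), DMF, 0 °C
Reagents that add atoms: none
Why: SN2 displacement of a secondary methanesulfonate by the caesium salt of a monoprotected hydroperoxide proceeds with inversion and converts the (6'R)-mesylate into the (6'S)-peroxyketal; the hydroperoxide is kept in excess over CsOH so that no free hydroxide is left to open the lactone.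

Step 15
Reactants: 24 4-{[(2Z,6S)-3-{[(tert-butyldiphenylsilyl)oxy]methyl}-6-[(2-methoxypropan-2-yl)peroxy]-7-methylocta-2,7-dien-1-yl]oxy}-5-methyl-2H-chromen-2-one
Product: 26 4-{[(2Z,6S)-6-hydroperoxy-3-(hydroxymethyl)-7-methylocta-2,7-dien-1-yl]oxy}-5-methyl-2H-chromen-2-one, via desilylated peroxyketal 25 (not isolated)
Conditions: Bu4NF/AcOH (1:1, 1.5 equiv), THF, 0 °C → rt; then AcOH/H2O (4:1), rt
Reagents that add atoms: none
Why: Acetic acid-buffered fluoride cleaves the Si–O bond of the primary silyl ether without base-induced Kornblum–DeLaMare fragmentation, and aqueous acetic acid then hydrolyses the peroxyketal to the hydroperoxide with loss of acetone and methanol, neither operation touching C6', the O–O bond or the olefin geometry.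

Compound list
1 | methyl acrylate | C=CC(=O)OC | starting material
2 | (4-methoxybenzyloxy)acetaldehyde | O=CCOCc1ccc(OC)cc1 | starting material
3 | methyl 3-hydroxy-4-[(4-methoxybenzyl)oxy]-2-methylidenebutanoate (racemic) | C=C(C(=O)OC)C(O)COCc1ccc(OC)cc1 | intermediate
4 | 4-[(4-methoxybenzyl)oxy]-2-methylidenebutane-1,3-diol (racemic) | C=C(CO)C(O)COCc1ccc(OC)cc1 | intermediate
5 | 3-{[(tert-butyldiphenylsilyl)oxy]methyl}-1-[(4-methoxybenzyl)oxy]but-3-en-2-ol (racemic) | C=C(CO[Si](c1ccccc1)(c1ccccc1)C(C)(C)C)C(O)COCc1ccc(OC)cc1 | intermediate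
6 | 3-methylbut-3-en-2-one | CC(=O)C(C)=C | starting material
7 | 3,3-dimethoxy-2-methylbut-1-ene | C=C(C)C(C)(OC)OC | intermediate
8 | mixed ketal: 3-{[(tert-butyldiphenylsilyl)oxy]methyl}-2-[(2-methoxy-3-methylbut-3-en-2-yl)oxy]-1-[(4-methoxybenzyl)oxy]but-3-ene (diastereomer mixture) | C=C(CO[Si](c1ccccc1)(c1ccccc1)C(C)(C)C)C(COCc1ccc(OC)cc1)OC(C)(OC)C(C)=C | intermediate (not isolated)
9 | allyl dienyl ether: 3-{[(tert-butyldiphenylsilyl)oxy]methyl}-1-[(4-methoxybenzyl)oxy]-2-[(3-methylbuta-1,3-dien-2-yl)oxy]but-3-ene (racemic) | C=C(CO[Si](c1ccccc1)(c1ccccc1)C(C)(C)C)C(COCc1ccc(OC)cc1)OC(=C)C(C)=C | intermediate (not isolated)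
10 | (6Z)-6-{[(tert-butyldiphenylsilyl)oxy]methyl}-8-[(4-methoxybenzyl)oxy]-2-methylocta-1,6-dien-3-one (CH2OTBDPS cis to CH2OPMB) | C=C(C)C(=O)CC/C(=C/COCc1ccc(OC)cc1)CO[Si](c1ccccc1)(c1ccccc1)C(C)(C)C | intermediate
11 | (3R,6Z)-6-{[(tert-butyldiphenylsilyl)oxy]methyl}-8-[(4-methoxybenzyl)oxy]-2-methylocta-1,6-dien-3-ol | C=C(C)[C@@H](CC/C(=C/COCc1ccc(OC)cc1)CO[Si](c1ccccc1)(c1ccccc1)C(C)(C)C)O | intermediate
12 | (3R,6Z)-6-{[(tert-butyldiphenylsilyl)oxy]methyl}-8-[(4-methoxybenzyl)oxy]-2-methyl-3-[(triethylsilyl)oxy]octa-1,6-diene | C=C(C)[C@@H](CC/C(=C/COCc1ccc(OC)cc1)CO[Si](c1ccccc1)(c1ccccc1)C(C)(C)C)O[Si](CC)(CC)CC | intermediate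
13 | (2Z,6R)-3-{[(tert-butyldiphenylsilyl)oxy]methyl}-7-methyl-6-[(triethylsilyl)oxy]octa-2,7-dien-1-ol | C=C(C)[C@@H](CC/C(=C/CO)CO[Si](c1ccccc1)(c1ccccc1)C(C)(C)C)O[Si](CC)(CC)CC | intermediate
14 | 6-methylsalicylic acid (2-hydroxy-6-methylbenzoic acid) | Cc1cccc(O)c1C(=O)O | starting material
15 | (2Z,6R)-3-{[(tert-butyldiphenylsilyl)oxy]methyl}-7-methyl-6-[(triethylsilyl)oxy]octa-2,7-dien-1-yl 2-hydroxy-6-methylbenzoate | C=C(C)[C@@H](CC/C(=C/COC(=O)c1c(C)cccc1O)CO[Si](c1ccccc1)(c1ccccc1)C(C)(C)C)O[Si](CC)(CC)CC | intermediate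
16 | ketenylidenetriphenylphosphorane | O=C=C=P(c1ccccc1)(c1ccccc1)c1ccccc1 | starting material
17 | ester ylide: (2Z,6R)-3-{[(tert-butyldiphenylsilyl)oxy]methyl}-7-methyl-6-[(triethylsilyl)oxy]octa-2,7-dien-1-yl 2-methyl-6-{[2-(triphenyl-λ5-phosphanylidene)acetyl]oxy}benzoate | C=C(C)[C@@H](CC/C(=C/COC(=O)c1c(C)cccc1OC(=O)C=P(c1ccccc1)(c1ccccc1)c1ccccc1)CO[Si](c1ccccc1)(c1ccccc1)C(C)(C)C)O[Si](CC)(CC)CC | intermediate (not isolated)
18 | 4-{[(2Z,6R)-3-{[(tert-butyldiphenylsilyl)oxy]methyl}-7-methyl-6-[(triethylsilyl)oxy]octa-2,7-dien-1-yl]oxy}-5-methyl-2H-chromen-2-one | C=C(C)[C@@H](CC/C(=C/COc1cc(=O)oc2cccc(C)c12)CO[Si](c1ccccc1)(c1ccccc1)C(C)(C)C)O[Si](CC)(CC)CC | intermediate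
19 | 4-{[(2Z,6R)-3-{[(tert-butyldiphenylsilyl)oxy]methyl}-6-hydroxy-7-methylocta-2,7-dien-1-yl]oxy}-5-methyl-2H-chromen-2-one | C=C(C)[C@@H](CC/C(=C/COc1cc(=O)oc2cccc(C)c12)CO[Si](c1ccccc1)(c1ccccc1)C(C)(C)C)O | intermediate
20 | (3R,6Z)-6-{[(tert-butyldiphenylsilyl)oxy]methyl}-2-methyl-8-[(5-methyl-2-oxo-2H-chromen-4-yl)oxy]octa-1,6-dien-3-yl methanesulfonate | C=C(C)[C@@H](CC/C(=C/COc1cc(=O)oc2cccc(C)c12)CO[Si](c1ccccc1)(c1ccccc1)C(C)(C)C)OS(C)(=O)=O | intermediate
21 | 2,3-dimethylbut-2-ene | CC(C)=C(C)C | starting material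
22 | acetone O-oxide (carbonyl oxide) | CC(C)=[O+][O-] | intermediate (not isolated)
23 | 2-methoxyprop-2-yl hydroperoxide | COC(C)(C)OO | intermediate
24 | 4-{[(2Z,6S)-3-{[(tert-butyldiphenylsilyl)oxy]methyl}-6-[(2-methoxypropan-2-yl)peroxy]-7-methylocta-2,7-dien-1-yl]oxy}-5-methyl-2H-chromen-2-one | C=C(C)[C@H](CC/C(=C/COc1cc(=O)oc2cccc(C)c12)CO[Si](c1ccccc1)(c1ccccc1)C(C)(C)C)OOC(C)(C)OC | intermediate
25 | 4-{[(2Z,6S)-3-(hydroxymethyl)-6-[(2-methoxypropan-2-yl)peroxy]-7-methylocta-2,7-dien-1-yl]oxy}-5-methyl-2H-chromen-2-one | C=C(C)[C@H](CC/C(=C/COc1cc(=O)oc2cccc(C)c12)CO)OOC(C)(C)OC | intermediate (not isolated)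
26 | 4-{[(2Z,6S)-6-hydroperoxy-3-(hydroxymethyl)-7-methylocta-2,7-dien-1-yl]oxy}-5-methyl-2H-chromen-2-one (CNP0171309.1) | C=C(C)[C@H](CC/C(=C/COc1cc(=O)oc2cccc(C)c12)CO)OO | target

Total step count: 15.
Longest linear sequence: 13 steps (steps 1–3, 5–12, 14 and 15); steps 4 and 13 prepare reagents.

Steps most likely to fail

Step 10. After the fast O-acylation, the olefination of the ester carbonyl, which is twisted out of conjugation and shielded by the peri methyl group, may stall. The ylide would then be hydrolysed on work-up, or forcing conditions would trigger a [3,3] shift of the allyl group to C3. The fallback sets out from allylic alcohol 13 and returns at 18. 4-Hydroxy-5-methyl-2H-chromen-2-one F1 is made from commercial 1-(2-hydroxy-6-methylphenyl)ethanone (NaH, diethyl carbonate, toluene, reflux). It is then etherified with 13 under Mitsunobu conditions (PPh3, diisopropyl azodicarboxylate, THF, 0 °C → rt). O-Alkylation at the C4 oxygen is the expected main pathway with a primary allylic alcohol; the 2-alkoxychromone and C3-allyl isomers would be removed by chromatography.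

Step 14. The bulky peroxide anion may attack the unhindered terminal methylene (SN2' transposition to an achiral primary allylic peroxide), the allylic mesylate may ionise with erosion of configuration, or E2 elimination may give the diene. The fallback sets out from alcohol 19 and returns at target 26.
- Mitsunobu reaction of 19 with 2-nitrobenzenesulfonylhydrazide (PPh3, diethyl azodicarboxylate, N-methylmorpholine, THF, −30 °C → rt) gives an allylic diazene that loses N2 with 1,3-transposition. The product is the prenyl-type olefin 4-{[(2Z)-3-{[(tert-butyldiphenylsilyl)oxy]methyl}-7-methylocta-2,6-dien-1-yl]oxy}-5-methyl-2H-chromen-2-one F2.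
- Dye-sensitised photooxygenation (O2, tetraphenylporphyrin, hν, CH2Cl2, 0 °C; Schenck ene reaction) attacks the electron-rich 6',7'-olefin and gives the racemic 6'-hydroperoxide silyl ether F3, which is separated from its tertiary regioisomer.
- HPLC on a chiral stationary phase delivers the (6'S)-hydroperoxide silyl ether F4.
- Desilylation with Bu4NF/AcOH (THF, 0 °C) gives 26.

Step 5. The axial arrangement of CH2OPMB may compete in the chair and erode the olefin geometry, and the dienyl ether or the isopropenyl ketone may polymerise at 110 °C. The fallback sets out from aldehyde 2 and returns at 12.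
- Base-catalysed Michael addition (KOt-Bu cat., THF) of commercial methyl bis(2,2,2-trifluoroethyl)phosphonoacetate to N-methoxy-N-methylacrylamide gives methyl 2-[bis(2,2,2-trifluoroethoxy)phosphoryl]-5-[methoxy(methyl)amino]-5-oxopentanoate F5.
- Still–Gennari olefination of 2 (KN(SiMe3)2, 18-crown-6, THF, −78 °C) gives the (Z)-enoate Weinreb amide methyl (2Z)-5-[methoxy(methyl)amino]-2-{2-[(4-methoxybenzyl)oxy]ethylidene}-5-oxopentanoate F6.
- CH2=C(CH3)MgBr (THF, −40 °C) adds to the amide to give methyl (2Z)-2-{2-[(4-methoxybenzyl)oxy]ethylidene}-6-methyl-5-oxohept-6-enoate F7.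
- Corey–Bakshi–Shibata reduction as in step 6 gives methyl (2Z,5R)-5-hydroxy-2-{2-[(4-methoxybenzyl)oxy]ethylidene}-6-methylhept-6-enoate F8.
- Silylation without delay (Et3SiCl, imidazole), to forestall lactonisation, gives methyl (2Z,5R)-2-{2-[(4-methoxybenzyl)oxy]ethylidene}-6-methyl-5-[(triethylsilyl)oxy]hept-6-enoate F9.
- i-Bu2AlH (CH2Cl2, −78 °C) gives (2Z,5R)-2-{2-[(4-methoxybenzyl)oxy]ethylidene}-6-methyl-5-[(triethylsilyl)oxy]hept-6-en-1-ol F10, and TBDPSCl/imidazole then gives 12.

Further compounds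
F1 | step 10 | 4-hydroxy-5-methyl-2H-chromen-2-one | Cc1cccc2oc(=O)cc(O)c12
F2 | step 14 | 4-{[(2Z)-3-{[(tert-butyldiphenylsilyl)oxy]methyl}-7-methylocta-2,6-dien-1-yl]oxy}-5-methyl-2H-chromen-2-one | CC(C)=CCC/C(=C/COc1cc(=O)oc2cccc(C)c12)CO[Si](c1ccccc1)(c1ccccc1)C(C)(C)C
F3 | step 14 | 4-{[(2Z)-3-{[(tert-butyldiphenylsilyl)oxy]methyl}-6-hydroperoxy-7-methylocta-2,7-dien-1-yl]oxy}-5-methyl-2H-chromen-2-one (racemic at C6') | C=C(C)C(CC/C(=C/COc1cc(=O)oc2cccc(C)c12)CO[Si](c1ccccc1)(c1ccccc1)C(C)(C)C)OO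
F4 | step 14 | 4-{[(2Z,6S)-3-{[(tert-butyldiphenylsilyl)oxy]methyl}-6-hydroperoxy-7-methylocta-2,7-dien-1-yl]oxy}-5-methyl-2H-chromen-2-one | C=C(C)[C@H](CC/C(=C/COc1cc(=O)oc2cccc(C)c12)CO[Si](c1ccccc1)(c1ccccc1)C(C)(C)C)OO
F5 | step 5 | methyl 2-[bis(2,2,2-trifluoroethoxy)phosphoryl]-5-[methoxy(methyl)amino]-5-oxopentanoate | COC(=O)C(CCC(=O)N(C)OC)P(=O)(OCC(F)(F)F)OCC(F)(F)F
F6 | step 5 | methyl (2Z)-5-[methoxy(methyl)amino]-2-{2-[(4-methoxybenzyl)oxy]ethylidene}-5-oxopentanoate | CON(C)C(=O)CC/C(=C/COCc1ccc(OC)cc1)C(=O)OC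
F7 | step 5 | methyl (2Z)-2-{2-[(4-methoxybenzyl)oxy]ethylidene}-6-methyl-5-oxohept-6-enoate | C=C(C)C(=O)CC/C(=C/COCc1ccc(OC)cc1)C(=O)OC
F8 | step 5 | methyl (2Z,5R)-5-hydroxy-2-{2-[(4-methoxybenzyl)oxy]ethylidene}-6-methylhept-6-enoate | C=C(C)[C@@H](CC/C(=C/COCc1ccc(OC)cc1)C(=O)OC)O
F9 | step 5 | methyl (2Z,5R)-2-{2-[(4-methoxybenzyl)oxy]ethylidene}-6-methyl-5-[(triethylsilyl)oxy]hept-6-enoate | C=C(C)[C@@H](CC/C(=C/COCc1ccc(OC)cc1)C(=O)OC)O[Si](CC)(CC)CC
F10 | step 5 | (2Z,5R)-2-{2-[(4-methoxybenzyl)oxy]ethylidene}-6-methyl-5-[(triethylsilyl)oxy]hept-6-en-1-ol | C=C(C)[C@@H](CC/C(=C/COCc1ccc(OC)cc1)CO)O[Si](CC)(CC)CC
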